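**Retrosynthetic overview**

1. Ring A is the benzene ring, with primed locants: C1′ (CH2 bridge), C2′ (OH), C3′ (prenyl), C4′ (OH), C5′ (isobutyryl), C6′ (OMe); ring B is the 4-hydroxypyran-2-one. The route rests on the strict alternation of oxygen and carbon substituents around ring A, which maps C1′–C4′ onto a 3-alkoxyvinylketene and C5′–C6′ onto a 1-methoxyalkyne.
2. Last bond: C1′–CH2–C3 (ring B) is cut to the acylphloroglucinol 23 (C1′–H), pyranone 28 and a one-carbon iminium salt (Mannich reaction, then capture of a methylene dione).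
3. 23 goes back (PMB cleavage, carbinol oxidation, desilylation) to phenol 20, whose ring A is cut at C4′–C5′, C6′–C1′ and C3′–C4′ into cyclobutenone 10 and ynol ether 15 (Danheiser benzannulation).
4. 10 comes from prenylketene and 4-methoxybenzyl ethynyl ether by [2+2] addition; 15 from lithium methoxyacetylide and isobutyraldehyde; 28 from γ-acylation of a β-keto ester dianion and lactonisation.
5. Ring order: ring B is made separately (step 12), ring A is formed in step 7, and the two rings are joined in step 13.

Key step: step 7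

Remark: the target has no stereocentre; 10, 14, 15, 17 to 21 and 27 are carried as racemates or diastereomer mixtures, and every one of these centres is erased by step 9 (ring A series) or step 12 (ring B series). PMB = 4-methoxybenzyl, TBS = tert-butyldimethylsilyl, prenyl = 3-methylbut-2-en-1-yl.

**Route**

Step 1
Reactants: 1 4-methoxybenzyl alcohol; 2 trichloroethylene
Product: 3 1-{[(E)-1,2-dichloroethenyl]oxymethyl}-4-methoxybenzene
Conditions: KH, THF, 0 °C; then 2, −50 °C → rt
Reagents that add atoms: none
Why: Vinylic substitution by elimination–addition: the potassium alkoxide adds to trichloroethylene with loss of chloride to give the dichlorovinyl ether that is the standard precursor of ynol ethers, and its E geometry is of no consequence because both chlorines are removed in step 2.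

Step 2
Reactants: 3 1-{[(E)-1,2-dichloroethenyl]oxymethyl}-4-methoxybenzene
Product: 6 1-[(ethynyloxy)methyl]-4-methoxybenzene (4-methoxybenzyl ethynyl ether), via chloroethynyl ether 4 (not isolated), via lithium acetylide 5 (not isolated)
Conditions: n-BuLi (2.2 equiv), Et2O, −78 → −40 °C; H2O, −78 °C; extracted cold, used at once below 0 °C
Reagents that add atoms: none
Why: Base-induced dehydrochlorination followed by chlorine–lithium exchange: the first equivalent of n-BuLi eliminates HCl to 4, the second exchanges the remaining chlorine to give 5, which is protonated cold; benzyl ynol ethers undergo [3,3]-sigmatropic rearrangement only on warming, so 6 is kept cold and used directly.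

Step 3
Reactants: 7 5-methylhex-4-enoic acid
Product: 8 5-methylhex-4-enoyl chloride
Conditions: (COCl)2, DMF (cat.), CH2Cl2, 0 °C → rt; volatiles removed
Reagents that add atoms: oxalyl chloride, ClC(=O)C(=O)Cl
Why: Acid chloride formation with oxalyl chloride under chloroiminium (DMF) catalysis, run without heating so that the HCl formed should not add to the trisubstituted olefin.

Step 4
Reactants: 8 5-methylhex-4-enoyl chloride; 6 4-methoxybenzyl ethynyl ether
Product: 10 3-[(4-methoxybenzyl)oxy]-4-(3-methylbut-2-en-1-yl)cyclobut-2-en-1-one (racemic), via prenylketene 9 (not isolated)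
Conditions: Et3N, Et2O, 0 °C → rt, slow addition of 8
Reagents that add atoms: none
Why: Dehydrochlorination of 8 gives monoalkylketene 9, which is trapped in a ketene–alkoxyalkyne [2+2] cycloaddition in which the nucleophilic CH terminus of 6 bonds to the ketene carbonyl carbon, so that OPMB ends at C3 and the prenyl-bearing carbon at C4 of the cyclobutenone; the C4 stereocentre forms racemic and disappears in step 7.

Step 5
Reactants: 11 chloroacetaldehyde dimethyl acetal; 12 isobutyraldehyde
Product: 14 1-methoxy-4-methylpent-1-yn-3-ol (racemic), via lithium methoxyacetylide 13 (not isolated)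
Conditions: LiNEt2 (3.1 equiv, from Et2NH and n-BuLi), THF, 0 °C; then 12, −78 → 0 °C; aq. NaHCO3
Reagents that add atoms: none
Why: Two eliminations and a deprotonation by LiNEt2 convert the chloroacetal into 13, which adds to the aldehyde carbonyl (acetylide 1,2-addition) to give the racemic carbinol; the bicarbonate work-up avoids the acid-induced Meyer–Schuster rearrangement to the unsaturated ester.

Step 6
Reactants: 14 1-methoxy-4-methylpent-1-yn-3-ol
Product: 15 tert-butyl[(1-methoxy-4-methylpent-1-yn-3-yl)oxy]dimethylsilane (racemic)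
Conditions: TBSCl, imidazole, DMF, rt; purified on Et3N-deactivated silica
Reagents that add atoms: tert-butyldimethylsilyl chloride, CC(C)(C)[Si](C)(C)Cl
Why: Imidazole-mediated silylation of a secondary alcohol masks the future ketone oxygen under base-buffered conditions that the acid-sensitive ynol ether tolerates; the stereocentre is untouched.

Step 7
Reactants: 10 3-[(4-methoxybenzyl)oxy]-4-(3-methylbut-2-en-1-yl)cyclobut-2-en-1-one; 15 tert-butyl[(1-methoxy-4-methylpent-1-yn-3-yl)oxy]dimethylsilane
Product: 20 2-{1-[(tert-butyldimethylsilyl)oxy]-2-methylpropyl}-3-methoxy-5-[(4-methoxybenzyl)oxy]-6-(3-methylbut-2-en-1-yl)phenol (racemic), via vinylketene 16 (not isolated), via vinylcyclobutenone 17 (not isolated), via dienylketene 18 (not isolated), via cyclohexadienone 19 (not isolated)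
Conditions: 15 (1.5 equiv), PhMe, 90 °C then 120 °C, sealed tube under Ar
Reagents that add atoms: none
Why: Heating opens cyclobutenone 10 by conrotatory 4π electrocyclic cleavage of its C1–C4 bond to the 3-alkoxyvinylketene 16, whose ketene C=C adds [2+2] to the electron-rich alkyne 15 to form the C4′–C5′ and C6′–C1′ bonds in vinylcyclobutenone 17. A second 4π opening gives dienylketene 18 (reversible, so the wrong olefin geometry drains back through 17), and ring A then closes at C3′–C4′ by thermal disrotatory 6π electrocyclisation to dienone 19, which tautomerises to the C4′ phenol 20. The closest known reaction type is the Danheiser benzannulation of cyclobutenones with 1-alkoxyalkynes to resorcinol monoethers. No stereocentre is created: C4 of 10 becomes the sp2 carbon C3′, and the silyloxy carbinol centre of 15 is carried through racemic and erased in step 9. The step needs regioselectivity in the [2+2] event, and the polarisation of the ynol ether secures it, because its nucleophilic carbon (future C5′) attacks the electrophilic ketene carbon (future C4′), which places OMe at C6′ between C1′–H and the masked acyl carbon. Chemoselectivity for the ynol ether over the prenyl olefin follows from the far higher nucleophilicity of the alkyne, the methyl ynol ether has no β-hydrogen through which it could fragment on heating, and the neutral conditions should leave the PMB ether, the silyl ether and the prenyl group untouched.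

Step 8
Reactants: 20 2-{1-[(tert-butyldimethylsilyl)oxy]-2-methylpropyl}-3-methoxy-5-[(4-methoxybenzyl)oxy]-6-(3-methylbut-2-en-1-yl)phenol
Product: 21 2-(1-hydroxy-2-methylpropyl)-3-methoxy-5-[(4-methoxybenzyl)oxy]-6-(3-methylbut-2-en-1-yl)phenol (racemic)
Conditions: Bu4NF, THF, 0 °C → rt; H2O; crude product used directly
Reagents that add atoms: none
Why: Fluoride-induced Si–O cleavage (desilylation) releases the benzylic alcohol under basic conditions, which avoid ionisation of this very electron-rich carbinol; the crude diol is taken on without chromatography.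

Step 9
Reactants: 21 2-(1-hydroxy-2-methylpropyl)-3-methoxy-5-[(4-methoxybenzyl)oxy]-6-(3-methylbut-2-en-1-yl)phenol
Product: 22 1-{2-hydroxy-6-methoxy-4-[(4-methoxybenzyl)oxy]-3-(3-methylbut-2-en-1-yl)phenyl}-2-methylpropan-1-one
Conditions: MnO2 (activated, excess), CH2Cl2, rt
Reagents that add atoms: none
Why: Heterogeneous MnO2 oxidation, selective for benzylic alcohols, gives the aryl ketone, which is stabilised by the hydrogen bond from the C4′ hydroxyl; phenol, prenyl and PMB groups should be left alone and the last stereocentre is removed.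

Step 10
Reactants: 22 1-{2-hydroxy-6-methoxy-4-[(4-methoxybenzyl)oxy]-3-(3-methylbut-2-en-1-yl)phenyl}-2-methylpropan-1-one
Product: 23 1-[2,4-dihydroxy-6-methoxy-3-(3-methylbut-2-en-1-yl)phenyl]-2-methylpropan-1-one
Conditions: CF3CO2H, 1,3,5-trimethoxybenzene (5 equiv), CH2Cl2, 0 °C, short reaction time; aq. NaHCO3
Reagents that add atoms: none
Why: Acidolysis of the PMB aryl ether (SN1 cleavage) in which the 4-methoxybenzyl cation is intercepted by the more nucleophilic 1,3,5-trimethoxybenzene (Friedel–Crafts capture) before it can attack C1′–H, while the short cold exposure limits acid-induced chroman closure onto the prenyl group.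

Step 11
Reactants: 24 methyl 3-oxopentanoate; 25 N-methoxy-N-methylpropanamide
Product: 27 methyl 4-methyl-3,5-dioxoheptanoate (racemic), via dilithium dianion 26 (not isolated)
Conditions: LiN(i-Pr)2 (2.1 equiv), THF, −78 → 0 °C; then 25, −78 °C → rt; 1 M HCl
Reagents that add atoms: none
Why: γ-Acylation of a β-keto ester dianion by an N-methoxy-N-methyl amide, whose chelated tetrahedral adduct survives until work-up and so stops at the ketone stage; the new C4 stereocentre is racemic, enolisable and lost in step 12.

Step 12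
Reactants: 27 methyl 4-methyl-3,5-dioxoheptanoate
Product: 28 6-ethyl-4-hydroxy-5-methyl-2H-pyran-2-one
Conditions: DBU (1.1 equiv), PhMe, reflux; then 1 M HCl
Reagents that add atoms: none
Why: Base-promoted lactonisation (intramolecular O-acylation of the C5 enolate onto the methyl ester) of the 3,5-dioxo ester closes ring B as the 4-hydroxypyran-2-one.

Step 13
Reactants: 28 6-ethyl-4-hydroxy-5-methyl-2H-pyran-2-one; 23 1-[2,4-dihydroxy-6-methoxy-3-(3-methylbut-2-en-1-yl)phenyl]-2-methylpropan-1-one
Product: 31 3-{[2,4-dihydroxy-6-methoxy-3-(3-methylbut-2-en-1-yl)-5-(2-methylpropanoyl)phenyl]methyl}-6-ethyl-4-hydroxy-5-methyl-2H-pyran-2-one, via Mannich base hydroiodide 29 (not isolated), via methylene pyrandione 30 (not isolated)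
Conditions: 28 (1.05 equiv), CH2=NMe2+ I− (1.0 equiv), MeCN, rt; then 23, NaOAc, 70 °C
Reagents that add atoms: N,N-dimethylmethyleneiminium iodide, C=[N+](C)C.[I-]
Why: Mannich reaction at the nucleophilic C3 of the pyranone gives 29, buffered heating expels dimethylamine (retro-Mannich-type elimination) to the methylene dione 30, and this Michael acceptor is captured by C1′ of 23 in a Friedel–Crafts-type conjugate addition, C1′ being the only unsubstituted carbon of ring A so that the bridge can form at no other site.

**Compound list**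

1 | 4-methoxybenzyl alcohol | COc1ccc(CO)cc1 | starting material
2 | trichloroethylene | ClC=C(Cl)Cl | starting material
3 | 1-{[(E)-1,2-dichloroethenyl]oxymethyl}-4-methoxybenzene | COc1ccc(CO/C(Cl)=C\Cl)cc1 | intermediate
4 | 1-{[(chloroethynyl)oxy]methyl}-4-methoxybenzene | COc1ccc(COC#CCl)cc1 | intermediate (not isolated)
5 | lithium 2-[(4-methoxybenzyl)oxy]ethynide | COc1ccc(COC#C[Li])cc1 | intermediate (not isolated)
6 | 1-[(ethynyloxy)methyl]-4-methoxybenzene (4-methoxybenzyl ethynyl ether) | COc1ccc(COC#C)cc1 | intermediate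
7 | 5-methylhex-4-enoic acid | CC(C)=CCCC(=O)O | starting material
8 | 5-methylhex-4-enoyl chloride | CC(C)=CCCC(=O)Cl | intermediate
9 | 5-methylhexa-1,4-dien-1-one (prenylketene) | CC(C)=CCC=C=O | intermediate (not isolated)
10 | 3-[(4-methoxybenzyl)oxy]-4-(3-methylbut-2-en-1-yl)cyclobut-2-en-1-one (racemic) | O=C1C=C(OCc2ccc(OC)cc2)C1CC=C(C)C | intermediate
11 | chloroacetaldehyde dimethyl acetal (2-chloro-1,1-dimethoxyethane) | COC(CCl)OC | starting material
12 | isobutyraldehyde | CC(C)C=O | starting material
13 | lithium methoxyethynide | COC#C[Li] | intermediate (not isolated)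
14 | 1-methoxy-4-methylpent-1-yn-3-ol (racemic) | COC#CC(O)C(C)C | intermediate
15 | tert-butyl[(1-methoxy-4-methylpent-1-yn-3-yl)oxy]dimethylsilane (racemic) | COC#CC(O[Si](C)(C)C(C)(C)C)C(C)C | intermediate
16 | 3-[(4-methoxybenzyl)oxy]-7-methylocta-1,3,6-trien-1-one (vinylketene, olefin geometry not fixed) | O=C=CC(OCc1ccc(OC)cc1)=CCC=C(C)C | intermediate (not isolated)
17 | 2-{1-[(tert-butyldimethylsilyl)oxy]-2-methylpropyl}-3-methoxy-4-{1-[(4-methoxybenzyl)oxy]-5-methylhexa-1,4-dien-1-yl}cyclobut-2-en-1-one (diastereomer mixture) | O=C1C(C(O[Si](C)(C)C(C)(C)C)C(C)C)=C(OC)C1C(OCc2ccc(OC)cc2)=CCC=C(C)C | intermediate (not isolated)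
18 | 2-{1-[(tert-butyldimethylsilyl)oxy]-2-methylpropyl}-3-methoxy-5-[(4-methoxybenzyl)oxy]-9-methyldeca-1,3,5,8-tetraen-1-one (dienylketene, racemic) | O=C=C(C(O[Si](C)(C)C(C)(C)C)C(C)C)C(OC)=CC(OCc1ccc(OC)cc1)=CCC=C(C)C | intermediate (not isolated)
19 | 2-{1-[(tert-butyldimethylsilyl)oxy]-2-methylpropyl}-3-methoxy-5-[(4-methoxybenzyl)oxy]-6-(3-methylbut-2-en-1-yl)cyclohexa-2,4-dien-1-one (diastereomer mixture) | O=C1C(C(O[Si](C)(C)C(C)(C)C)C(C)C)=C(OC)C=C(OCc2ccc(OC)cc2)C1CC=C(C)C | intermediate (not isolated)
20 | 2-{1-[(tert-butyldimethylsilyl)oxy]-2-methylpropyl}-3-methoxy-5-[(4-methoxybenzyl)oxy]-6-(3-methylbut-2-en-1-yl)phenol (racemic) | COc1cc(OCc2ccc(OC)cc2)c(CC=C(C)C)c(O)c1C(O[Si](C)(C)C(C)(C)C)C(C)C | intermediate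
21 | 2-(1-hydroxy-2-methylpropyl)-3-methoxy-5-[(4-methoxybenzyl)oxy]-6-(3-methylbut-2-en-1-yl)phenol (racemic) | COc1cc(OCc2ccc(OC)cc2)c(CC=C(C)C)c(O)c1C(O)C(C)C | intermediate
22 | 1-{2-hydroxy-6-methoxy-4-[(4-methoxybenzyl)oxy]-3-(3-methylbut-2-en-1-yl)phenyl}-2-methylpropan-1-one | COc1cc(OCc2ccc(OC)cc2)c(CC=C(C)C)c(O)c1C(=O)C(C)C | intermediate
23 | 1-[2,4-dihydroxy-6-methoxy-3-(3-methylbut-2-en-1-yl)phenyl]-2-methylpropan-1-one | COc1cc(O)c(CC=C(C)C)c(O)c1C(=O)C(C)C | intermediate
24 | methyl 3-oxopentanoate | CCC(=O)CC(=O)OC | starting material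
25 | N-methoxy-N-methylpropanamide | CCC(=O)N(C)OC | starting material
26 | dilithium dianion of methyl 3-oxopentanoate | C[CH-]C(=O)[CH-]C(=O)OC.[Li+].[Li+] | intermediate (not isolated)
27 | methyl 4-methyl-3,5-dioxoheptanoate (racemic) | CCC(=O)C(C)C(=O)CC(=O)OC | intermediate
28 | 6-ethyl-4-hydroxy-5-methyl-2H-pyran-2-one | CCc1oc(=O)cc(O)c1C | intermediate
29 | 3-[(dimethylamino)methyl]-6-ethyl-4-hydroxy-5-methyl-2H-pyran-2-one hydroiodide | CCc1oc(=O)c(C[NH+](C)C)c(O)c1C.[I-] | intermediate (not isolated)
30 | 6-ethyl-5-methyl-3-methylidene-2H-pyran-2,4(3H)-dione | CCC1=C(C)C(=O)C(=C)C(=O)O1 | intermediate (not isolated)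
31 | 3-{[2,4-dihydroxy-6-methoxy-3-(3-methylbut-2-en-1-yl)-5-(2-methylpropanoyl)phenyl]methyl}-6-ethyl-4-hydroxy-5-methyl-2H-pyran-2-one | CCc1oc(=O)c(Cc2c(O)c(CC=C(C)C)c(O)c(C(=O)C(C)C)c2OC)c(O)c1C | target

**Step count and risks**

Total step count: 13. Longest linear sequence: 8 steps (steps 1, 2, 4, 7, 8, 9, 10 and 13).

Steps most likely to fail:

Step 7. The 3-alkoxy-4-alkylcyclobutenone may open only sluggishly, and the vinylketene may then be consumed by dimerisation or by acylating the product phenol before the hindered ynol ether captures it. Fallback: ring A is taken from a preformed benzene ring by two directed ortho-metalations. This sets out from isobutyraldehyde 12, with commercial 5-methoxybenzene-1,3-diol as the arene, and returns to the route at 23. The diol is protected with MOMCl and i-Pr2NEt to give 1-methoxy-3,5-bis(methoxymethoxy)benzene F1. Lithiation with n-BuLi in THF at 0 °C takes place between the two MOM ethers, and transmetalation with CuBr·SMe2 followed by prenyl bromide should give 5-methoxy-1,3-bis(methoxymethoxy)-2-(3-methylbut-2-en-1-yl)benzene F2. A second lithiation (n-BuLi, TMEDA) at one of the two equivalent positions between OMe and OMOM, then addition to 12, gives 1-[6-methoxy-2,4-bis(methoxymethoxy)-3-(3-methylbut-2-en-1-yl)phenyl]-2-methylpropan-1-ol F3. Oxidation with Dess–Martin periodinane gives 1-[6-methoxy-2,4-bis(methoxymethoxy)-3-(3-methylbut-2-en-1-yl)phenyl]-2-methylpropan-1-one F4, and HCl in MeOH at rt removes both MOM groups to reach 23.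

Step 10. The released 4-methoxybenzyl cation may re-alkylate the free C1′ position, and the acid may add the C2′ or C4′ hydroxyl across the prenyl double bond (chroman closure). Fallback: the oxygen at C2′ is carried as a fluoride-labile 2-(trimethylsilyl)ethyl ether, so that no acid is needed. This sets out from trichloroethylene 2, with commercial 2-(trimethylsilyl)ethanol in the place of 1, uses 8 and 15 unchanged, and returns at 23. It also removes the heat-sensitive benzyl ynol ether 6 from steps 2 and 4. KH and 2 give {2-[(E)-1,2-dichloroethenyl]oxyethyl}trimethylsilane F5. Treatment with n-BuLi and then water gives [2-(ethynyloxy)ethyl]trimethylsilane F6, an alkyl ynol ether with no sigmatropic pathway. Acid chloride 8 and Et3N give 4-(3-methylbut-2-en-1-yl)-3-[2-(trimethylsilyl)ethoxy]cyclobut-2-en-1-one F7. Heating with 15 as in step 7 should give 2-{1-[(tert-butyldimethylsilyl)oxy]-2-methylpropyl}-3-methoxy-6-(3-methylbut-2-en-1-yl)-5-[2-(trimethylsilyl)ethoxy]phenol F8. Bu4NF at rt removes only the TBS group to give 2-(1-hydroxy-2-methylpropyl)-3-methoxy-6-(3-methylbut-2-en-1-yl)-5-[2-(trimethylsilyl)ethoxy]phenol F9, and MnO2 gives 1-{2-hydroxy-6-methoxy-3-(3-methylbut-2-en-1-yl)-4-[2-(trimethylsilyl)ethoxy]phenyl}-2-methylpropan-1-one F10. Finally Bu4NF or CsF in DMF at 60 °C fragments the silylethyl ether to 23; the para acyl group makes the phenoxide a good leaving group, and the basic conditions spare the prenyl group.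

Step 13. The methylene dione may be captured by a second pyranone unit (methylene-bis-pyranone), or may alkylate a phenol oxygen, faster than it attacks the hindered C1′ carbon. Fallback: the electrophile and nucleophile roles are exchanged. This sets out from 23 and returns at target 31. CH2=NMe2+ I− in MeCN at rt aminomethylates the only free ring position of 23 to give 1-{3-[(dimethylamino)methyl]-4,6-dihydroxy-2-methoxy-5-(3-methylbut-2-en-1-yl)phenyl}-2-methylpropan-1-one F11. Heating F11 with pyranone 28 in dioxane at 100 °C expels dimethylamine, and C3 of 28 adds to the exocyclic methylene thus formed at C1′. The arene cannot dimerise through carbon because ring A has no other unsubstituted position.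

**Further compounds**

F1 | step 7 | 1-methoxy-3,5-bis(methoxymethoxy)benzene | COCOc1cc(OC)cc(OCOC)c1
F2 | step 7 | 5-methoxy-1,3-bis(methoxymethoxy)-2-(3-methylbut-2-en-1-yl)benzene | COCOc1cc(OC)cc(OCOC)c1CC=C(C)C
F3 | step 7 | 1-[6-methoxy-2,4-bis(methoxymethoxy)-3-(3-methylbut-2-en-1-yl)phenyl]-2-methylpropan-1-ol (racemic) | COCOc1cc(OC)c(C(O)C(C)C)c(OCOC)c1CC=C(C)C
F4 | step 7 | 1-[6-methoxy-2,4-bis(methoxymethoxy)-3-(3-methylbut-2-en-1-yl)phenyl]-2-methylpropan-1-one | COCOc1cc(OC)c(C(=O)C(C)C)c(OCOC)c1CC=C(C)C
F5 | step 10 | {2-[(E)-1,2-dichloroethenyl]oxyethyl}trimethylsilane | C[Si](C)(C)CCO/C(Cl)=C\Cl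
F6 | step 10 | [2-(ethynyloxy)ethyl]trimethylsilane | C[Si](C)(C)CCOC#C
F7 | step 10 | 4-(3-methylbut-2-en-1-yl)-3-[2-(trimethylsilyl)ethoxy]cyclobut-2-en-1-one (racemic) | O=C1C=C(OCC[Si](C)(C)C)C1CC=C(C)C
F8 | step 10 | 2-{1-[(tert-butyldimethylsilyl)oxy]-2-methylpropyl}-3-methoxy-6-(3-methylbut-2-en-1-yl)-5-[2-(trimethylsilyl)ethoxy]phenol (racemic) | COc1cc(OCC[Si](C)(C)C)c(CC=C(C)C)c(O)c1C(O[Si](C)(C)C(C)(C)C)C(C)C
F9 | step 10 | 2-(1-hydroxy-2-methylpropyl)-3-methoxy-6-(3-methylbut-2-en-1-yl)-5-[2-(trimethylsilyl)ethoxy]phenol (racemic) | COc1cc(OCC[Si](C)(C)C)c(CC=C(C)C)c(O)c1C(O)C(C)C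
F10 | step 10 | 1-{2-hydroxy-6-methoxy-3-(3-methylbut-2-en-1-yl)-4-[2-(trimethylsilyl)ethoxy]phenyl}-2-methylpropan-1-one | COc1cc(OCC[Si](C)(C)C)c(CC=C(C)C)c(O)c1C(=O)C(C)C
F11 | step 13 | 1-{3-[(dimethylamino)methyl]-4,6-dihydroxy-2-methoxy-5-(3-methylbut-2-en-1-yl)phenyl}-2-methylpropan-1-one | COc1c(CN(C)C)c(O)c(CC=C(C)C)c(O)c1C(=O)C(C)C
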